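The target is disconnected at the C2–C3 bond that joins its two adjacent methine stereocentres, each of which carries a benzylic CH2. The acetoxymethyl group on C2 is read as a reduced carboxyl and the syringylmethyl group on C3 as a propenyl group cut back by one carbon and arylated. An ester-enolate [3,3]-sigmatropic (Ireland–Claisen) rearrangement then forms C2–C3 and sets both centres in one operation, relaying chirality from a single carbinol centre through a chair transition state. Its precursor is the (R,Z)-pent-3-en-2-yl ester of O-benzyl dihydroferulic acid, an acyclic ester with one easily set stereocentre.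

Key step: step 5

Remark on the chemistry (locants used throughout): C1 is the CH2OAc carbon, C2 and C3 are the methine carbons, C4 is the CH2 on the syringyl ring; the target is (2S,3R), with CH2OAc and CH3 anti when the chain ArCH2–C2–C3–CH2Ar' is drawn extended.

Step 1
Reactants: 1 3-(4-hydroxy-3-methoxyphenyl)propanoic acid (dihydroferulic acid)
Product: 2 3-[4-(benzyloxy)-3-methoxyphenyl]propanoic acid
Conditions: BnBr, NaOH, EtOH/H2O, reflux; then HCl (aq)
Reagents that add atoms: benzyl bromide, BrCc1ccccc1
Why: Williamson ether synthesis; in aqueous ethanolic hydroxide the phenoxide is far more nucleophilic than the carboxylate, so the phenol should be benzylated selectively and the acid recovered on acidification.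

Step 2
Reactants: 3 pent-3-yn-2-one
Product: 4 (R)-pent-3-yn-2-ol
Conditions: Ru[(R,R)-TsDPEN](p-cymene) (cat.), i-PrOH, rt
Reagents that add atoms: none
Why: Noyori-type asymmetric transfer hydrogenation of an alkynyl ketone; the alkynyl group takes the place an aryl group takes in aryl ketone reductions, so the (R,R) ligand should set the R carbinol centre, and the triple bond is not reduced.

Step 3
Reactants: 2 3-[4-(benzyloxy)-3-methoxyphenyl]propanoic acid; 4 (R)-pent-3-yn-2-ol
Product: 5 (2R)-pent-3-yn-2-yl 3-[4-(benzyloxy)-3-methoxyphenyl]propanoate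
Conditions: DCC, DMAP (cat.), CH2Cl2, 0 °C → rt
Reagents that add atoms: none
Why: Steglich esterification; acylation takes place at oxygen, so the carbinol configuration is retained.

Step 4
Reactants: 5 (2R)-pent-3-yn-2-yl 3-[4-(benzyloxy)-3-methoxyphenyl]propanoate
Product: 6 (2R,3Z)-pent-3-en-2-yl 3-[4-(benzyloxy)-3-methoxyphenyl]propanoate
Conditions: H2 (1 atm), Lindlar catalyst, quinoline, EtOAc, rt
Reagents that add atoms: none
Why: Lindlar semi-hydrogenation; syn delivery of H2 on the poisoned Pd surface should give the Z-alkene and stop there, leaving the benzyl ether and the allylic ester intact.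

Step 5
Reactants: 6 (2R,3Z)-pent-3-en-2-yl 3-[4-(benzyloxy)-3-methoxyphenyl]propanoate
Product: 10 (2S,3R,4E)-2-{[4-(benzyloxy)-3-methoxyphenyl]methyl}-3-methylhex-4-enoic acid, via lithium E(O)-enolate 7 (not isolated), via (E)-silyl ketene acetal 8 (not isolated), via trimethylsilyl ester 9 (not isolated)
Conditions: LDA, THF, −78 °C; TMSCl/Et3N, −78 °C → rt, then 60 °C; 1 M HCl
Reagents that add atoms: none
Why: Ireland–Claisen rearrangement, an ester-enolate [3,3]-sigmatropic shift: kinetic deprotonation of 6 by LDA in THF should give the E(O)-enolate 7 (CH2Ar trans to O–Li, cis to the allylic oxygen), silylation on oxygen fixes this geometry in 8, and 8 rearranges on warming through a concerted, suprafacial chair transition state to silyl ester 9, which the acidic work-up hydrolyses to 10. No ring is closed; the six-atom array O–C(OSi)=C···C=C–C exists only in the transition state and the C2–C3 bond is the one that forms. C3 is controlled by the carbinol centre of 6: with a Z-alkene, A(1,3) strain forces the carbinol methyl group into the equatorial position of the chair, so the new bond forms on the alkene face from which the C–O bond leaves, which should give 3R together with an E-propenyl group. C2 is controlled by the enolate geometry, since an E(O)-ketene acetal paired with a Z-alkene in a chair places CH2Ar and the C3 methyl syn along the acid chain, that is 2S. The step needs E(O)-selective enolisation and chair over boat selectivity; THF without a dipolar cosolvent secures the first and the acyclic, unconstrained substrate the second. The closest known reaction type is the rearrangement of silyl ketene acetals of allylic propanoates and 3-arylpropanoates with 1,3-chirality transfer from secondary allylic carbinols.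

Step 6
Reactants: 10 (2S,3R,4E)-2-{[4-(benzyloxy)-3-methoxyphenyl]methyl}-3-methylhex-4-enoic acid
Product: 11 (2S,3R,4E)-2-{[4-(benzyloxy)-3-methoxyphenyl]methyl}-3-methylhex-4-en-1-ol
Conditions: LiAlH4, THF, 0 °C → reflux; aqueous NaOH work-up
Reagents that add atoms: none
Why: Hydride reduction of the carboxylic acid to the primary alcohol; the alkene and the benzyl ether are inert and the carboxylate is not enolised, so C2 should not epimerise.

Step 7
Reactants: 11 (2S,3R,4E)-2-{[4-(benzyloxy)-3-methoxyphenyl]methyl}-3-methylhex-4-en-1-ol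
Product: 12 (2S,3R,4E)-2-{[4-(benzyloxy)-3-methoxyphenyl]methyl}-3-methylhex-4-en-1-yl acetate
Conditions: Ac2O, pyridine, DMAP (cat.), CH2Cl2, rt
Reagents that add atoms: acetic anhydride, CC(=O)OC(C)=O
Why: DMAP-catalysed O-acetylation of the only free hydroxyl installs the acetate of the target while both phenols are still masked.

Step 8
Reactants: 12 (2S,3R,4E)-2-{[4-(benzyloxy)-3-methoxyphenyl]methyl}-3-methylhex-4-en-1-yl acetate
Product: 13 (2S,3S)-2-{[4-(benzyloxy)-3-methoxyphenyl]methyl}-3-methyl-4-oxobutyl acetate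
Conditions: OsO4 (cat.), NaIO4, 2,6-lutidine, dioxane/H2O, rt
Reagents that add atoms: sodium periodate, [Na+].[O-]I(=O)(=O)=O; osmium tetroxide (catalytic oxygen carrier), O=[Os](=O)(=O)=O
Why: Lemieux–Johnson oxidative cleavage excises the propenyl terminus as acetaldehyde; the buffered medium should limit epimerisation of the α-branched aldehyde at C3, and the aryl ethers and the acetate are not affected (the descriptor at C3 changes to S only because the CIP priorities change).

Step 9
Reactants: 14 4-bromo-2,6-dimethoxyphenol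
Product: 15 2-(benzyloxy)-5-bromo-1,3-dimethoxybenzene
Conditions: BnBr, K2CO3, DMF, 60 °C
Reagents that add atoms: benzyl bromide, BrCc1ccccc1
Why: Williamson ether synthesis on the phenoxide; the aryl bromide is inert under these conditions.

Step 10
Reactants: 13 (2S,3S)-2-{[4-(benzyloxy)-3-methoxyphenyl]methyl}-3-methyl-4-oxobutyl acetate; 15 2-(benzyloxy)-5-bromo-1,3-dimethoxybenzene
Product: 18 (2S,3S,4RS)-4-[4-(benzyloxy)-3,5-dimethoxyphenyl]-2-{[4-(benzyloxy)-3-methoxyphenyl]methyl}-3-methylbutane-1,4-diyl diacetate, via arylmagnesium bromide 16 (not isolated), via bromomagnesium alkoxide 17 (not isolated)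
Conditions: 15, Mg, THF, reflux; then 13, THF, −78 °C; then Ac2O, DMAP (cat.), −78 °C → rt
Reagents that add atoms: acetic anhydride, CC(=O)OC(C)=O
Why: Grignard addition to the aldehyde, which at −78 °C should be much faster than attack on the acetate, followed by O-acylation of the magnesium alkoxide; the new benzylic centre at C4 forms without control, which does not matter because step 11 removes it.

Step 11
Reactants: 18 (2S,3S,4RS)-4-[4-(benzyloxy)-3,5-dimethoxyphenyl]-2-{[4-(benzyloxy)-3-methoxyphenyl]methyl}-3-methylbutane-1,4-diyl diacetate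
Product: 19 (2S,3R)-4-(4-hydroxy-3,5-dimethoxyphenyl)-2-[(4-hydroxy-3-methoxyphenyl)methyl]-3-methylbutyl acetate (CID 53359578)
Conditions: H2 (1 atm), 10% Pd/C, EtOAc/EtOH, rt
Reagents that add atoms: none
Why: Pd-catalysed hydrogenolysis should cleave the two O-benzyl ethers and the benzylic C–OAc bond in one operation, whereas the primary alkyl acetate and the two sp3 stereocentres are not touched.

Compound list
1 | 3-(4-hydroxy-3-methoxyphenyl)propanoic acid (dihydroferulic acid) | COc1cc(CCC(=O)O)ccc1O | starting material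
2 | 3-[4-(benzyloxy)-3-methoxyphenyl]propanoic acid | COc1cc(CCC(=O)O)ccc1OCc1ccccc1 | intermediate
3 | pent-3-yn-2-one | CC#CC(C)=O | starting material
4 | (R)-pent-3-yn-2-ol | C[C@@H](O)C#CC | intermediate
5 | (2R)-pent-3-yn-2-yl 3-[4-(benzyloxy)-3-methoxyphenyl]propanoate | COc1cc(CCC(=O)O[C@H](C)C#CC)ccc1OCc1ccccc1 | intermediate
6 | (2R,3Z)-pent-3-en-2-yl 3-[4-(benzyloxy)-3-methoxyphenyl]propanoate | COc1cc(CCC(=O)O[C@H](C)/C=C\C)ccc1OCc1ccccc1 | intermediate
7 | lithium E(O)-enolate of 6 (CH2Ar trans to O–Li) | [Li+].COc1cc(C/C=C(/[O-])O[C@H](C)/C=C\C)ccc1OCc1ccccc1 | intermediate (not isolated)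
8 | (E)-trimethylsilyl ketene acetal of 6 (CH2Ar trans to OSiMe3) | COc1cc(C/C=C(/O[Si](C)(C)C)O[C@H](C)/C=C\C)ccc1OCc1ccccc1 | intermediate (not isolated)
9 | trimethylsilyl (2S,3R,4E)-2-{[4-(benzyloxy)-3-methoxyphenyl]methyl}-3-methylhex-4-enoate | COc1cc(C[C@H](C(=O)O[Si](C)(C)C)[C@H](C)/C=C/C)ccc1OCc1ccccc1 | intermediate (not isolated)
10 | (2S,3R,4E)-2-{[4-(benzyloxy)-3-methoxyphenyl]methyl}-3-methylhex-4-enoic acid | COc1cc(C[C@H](C(=O)O)[C@H](C)/C=C/C)ccc1OCc1ccccc1 | intermediate
11 | (2S,3R,4E)-2-{[4-(benzyloxy)-3-methoxyphenyl]methyl}-3-methylhex-4-en-1-ol | COc1cc(C[C@H](CO)[C@H](C)/C=C/C)ccc1OCc1ccccc1 | intermediate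
12 | (2S,3R,4E)-2-{[4-(benzyloxy)-3-methoxyphenyl]methyl}-3-methylhex-4-en-1-yl acetate | COc1cc(C[C@H](COC(C)=O)[C@H](C)/C=C/C)ccc1OCc1ccccc1 | intermediate
13 | (2S,3S)-2-{[4-(benzyloxy)-3-methoxyphenyl]methyl}-3-methyl-4-oxobutyl acetate | COc1cc(C[C@H](COC(C)=O)[C@H](C)C=O)ccc1OCc1ccccc1 | intermediate
14 | 4-bromo-2,6-dimethoxyphenol | COc1cc(Br)cc(OC)c1O | starting material
15 | 2-(benzyloxy)-5-bromo-1,3-dimethoxybenzene | COc1cc(Br)cc(OC)c1OCc1ccccc1 | intermediate
16 | [4-(benzyloxy)-3,5-dimethoxyphenyl]magnesium bromide | COc1cc([Mg]Br)cc(OC)c1OCc1ccccc1 | intermediate (not isolated)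
17 | bromomagnesium alkoxide of the C4 carbinol (adduct of 16 and 13, both C4 epimers) | COc1cc(C[C@H](COC(C)=O)[C@H](C)C(O[Mg]Br)c2cc(OC)c(OCc3ccccc3)c(OC)c2)ccc1OCc1ccccc1 | intermediate (not isolated)
18 | (2S,3S,4RS)-4-[4-(benzyloxy)-3,5-dimethoxyphenyl]-2-{[4-(benzyloxy)-3-methoxyphenyl]methyl}-3-methylbutane-1,4-diyl diacetate | COc1cc(C[C@H](COC(C)=O)[C@H](C)C(OC(C)=O)c2cc(OC)c(OCc3ccccc3)c(OC)c2)ccc1OCc1ccccc1 | intermediate
19 | (2S,3R)-4-(4-hydroxy-3,5-dimethoxyphenyl)-2-[(4-hydroxy-3-methoxyphenyl)methyl]-3-methylbutyl acetate | COc1cc(C[C@H](COC(C)=O)[C@H](C)Cc2cc(OC)c(O)c(OC)c2)ccc1O | target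

Total step count: 11
Longest linear sequence: 9 steps (steps 1, 3, 4, 5, 6, 7, 8, 10, 11; the branch through step 2 is equally long)

Steps most likely to fail

1. Step 5 (key step). What may go wrong: partial enolisation to the Z(O)-enolate or leakage through a boat transition state, either of which erodes the configuration at C2; fragmentation of the lithium enolate before it is silylated is a second concern. Fallback: C2 is corrected under thermodynamic control on a γ-lactone instead of being fixed by the enolate geometry. The fallback sets out from 10 (taken on as a mixture of C2 epimers) and comes back to the route at 18. Oxidative cleavage of the acid itself (OsO4 cat., NaIO4, 2,6-lutidine, dioxane/H2O) should give (2RS,3S)-2-{[4-(benzyloxy)-3-methoxyphenyl]methyl}-3-methyl-4-oxobutanoic acid F1. Addition of Grignard reagent 16 (2.2 equiv, THF, −78 → 0 °C) with an acidic work-up should close the γ-lactone. DBU in toluene at 80 °C should then move its α-carbon to the favoured 3,4-trans arrangement, which is the C2/C3 relationship of the target, so that both C2 epimers converge on (3S,4S,5RS)-5-[4-(benzyloxy)-3,5-dimethoxyphenyl]-3-{[4-(benzyloxy)-3-methoxyphenyl]methyl}-4-methyloxolan-2-one F2. LiAlH4 (THF, 0 °C) should open it to (2S,3S,4RS)-4-[4-(benzyloxy)-3,5-dimethoxyphenyl]-2-{[4-(benzyloxy)-3-methoxyphenyl]methyl}-3-methylbutane-1,4-diol F3, and Ac2O/pyridine/DMAP should acetylate both hydroxyls to give 18.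

2. Step 10. What may go wrong: attack of the aryl Grignard reagent on the primary acetate, or enolisation of the α-branched aldehyde with loss of configuration at C3. Fallback: the polarity at C4 is reversed and the arene is joined by a nickel-catalysed reductive sp3–sp2 cross-electrophile coupling, so that neither a basic aryl nucleophile nor a benzylic oxygen is involved. It sets out from 13 and comes back to the route at 19. NaBH4 (THF/EtOH, 0 °C) should give (2S,3S)-2-{[4-(benzyloxy)-3-methoxyphenyl]methyl}-4-hydroxy-3-methylbutyl acetate F4. I2, PPh3 and imidazole (CH2Cl2, 0 °C) should convert it into (2S,3S)-2-{[4-(benzyloxy)-3-methoxyphenyl]methyl}-4-iodo-3-methylbutyl acetate F5. Coupling with aryl bromide 15 (NiBr2·glyme, 4,4'-di-tert-butyl-2,2'-bipyridine, Zn, NaI, DMA, 60 °C) should give (2S,3R)-4-[4-(benzyloxy)-3,5-dimethoxyphenyl]-2-{[4-(benzyloxy)-3-methoxyphenyl]methyl}-3-methylbutyl acetate F6, and H2 with Pd/C (EtOAc/EtOH, rt) should remove the two benzyl groups to give 19.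

3. Step 4. What may go wrong: over-reduction to the saturated ester or Z to E isomerisation on the catalyst; any E-ester would be carried through the rearrangement to the C3 epimer. Fallback: the semi-hydrogenation is avoided by the complementary pairing of an E-alkene with a Z(O)-enolate, which by the same chair analysis leads to the same acid. It sets out from 3 and 2 and comes back to the route at 10. Transfer hydrogenation of 3 with the enantiomeric (S,S) catalyst should give (S)-pent-3-yn-2-ol F7. Trans-hydroalumination with Red-Al (THF, 0 °C → rt) and protonolysis should give (2S,3E)-pent-3-en-2-ol F8. DCC/DMAP esterification with 2 should give (2S,3E)-pent-3-en-2-yl 3-[4-(benzyloxy)-3-methoxyphenyl]propanoate F9. Enolisation with LDA in THF/DMPU, which favours the Z(O) geometry, should give the lithium Z(O)-enolate F10 and, after TMSCl, the (Z)-silyl ketene acetal F11, whose chair [3,3] shift should lead to the same silyl ester 9 and, on hydrolysis, to 10.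

Further compounds
F1 | step 5 | (2RS,3S)-2-{[4-(benzyloxy)-3-methoxyphenyl]methyl}-3-methyl-4-oxobutanoic acid | COc1cc(CC(C(=O)O)[C@H](C)C=O)ccc1OCc1ccccc1
F2 | step 5 | (3S,4S,5RS)-5-[4-(benzyloxy)-3,5-dimethoxyphenyl]-3-{[4-(benzyloxy)-3-methoxyphenyl]methyl}-4-methyloxolan-2-one | COc1cc(C[C@H]2[C@H](C)C(c3cc(OC)c(OCc4ccccc4)c(OC)c3)OC2=O)ccc1OCc1ccccc1
F3 | step 5 | (2S,3S,4RS)-4-[4-(benzyloxy)-3,5-dimethoxyphenyl]-2-{[4-(benzyloxy)-3-methoxyphenyl]methyl}-3-methylbutane-1,4-diol | COc1cc(C[C@H](CO)[C@H](C)C(O)c2cc(OC)c(OCc3ccccc3)c(OC)c2)ccc1OCc1ccccc1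
F4 | step 10 | (2S,3S)-2-{[4-(benzyloxy)-3-methoxyphenyl]methyl}-4-hydroxy-3-methylbutyl acetate | COc1cc(C[C@H](COC(C)=O)[C@H](C)CO)ccc1OCc1ccccc1
F5 | step 10 | (2S,3S)-2-{[4-(benzyloxy)-3-methoxyphenyl]methyl}-4-iodo-3-methylbutyl acetate | COc1cc(C[C@H](COC(C)=O)[C@H](C)CI)ccc1OCc1ccccc1
F6 | step 10 | (2S,3R)-4-[4-(benzyloxy)-3,5-dimethoxyphenyl]-2-{[4-(benzyloxy)-3-methoxyphenyl]methyl}-3-methylbutyl acetate | COc1cc(C[C@H](COC(C)=O)[C@H](C)Cc2cc(OC)c(OCc3ccccc3)c(OC)c2)ccc1OCc1ccccc1
F7 | step 4 | (S)-pent-3-yn-2-ol | C[C@H](O)C#CC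
F8 | step 4 | (2S,3E)-pent-3-en-2-ol | C[C@H](O)/C=C/C
F9 | step 4 | (2S,3E)-pent-3-en-2-yl 3-[4-(benzyloxy)-3-methoxyphenyl]propanoate | COc1cc(CCC(=O)O[C@@H](C)/C=C/C)ccc1OCc1ccccc1
F10 | step 4 | lithium Z(O)-enolate of F9 (CH2Ar cis to O–Li) | [Li+].COc1cc(C/C=C(\[O-])O[C@@H](C)/C=C/C)ccc1OCc1ccccc1
F11 | step 4 | (Z)-trimethylsilyl ketene acetal of F9 (CH2Ar cis to OSiMe3) | COc1cc(C/C=C(\O[Si](C)(C)C)O[C@@H](C)/C=C/C)ccc1OCc1ccccc1
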